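The leftover I look for first in these flasks is free enzyme: capture agent turns complex into trapped intermediate, and that step has no way back.

    starting material + enzyme ⇌ complex (K1 = 5.9 M⁻¹, k1 = 5.1 × 10⁵ M⁻¹ min⁻¹)
    complex ⇌ enzyme + target (K2 = 0.042 M, k2 = 5000 min⁻¹)
    capture agent + complex → trapped intermediate (k3 = 56000 M⁻¹ min⁻¹)

common to all: capture agent 1.00 mM; enzyme 2.4 µM; time 20 min
- cedar: starting material 0.030 M
- maple: starting material 0.050 M
- alder: starting material 0.080 M
- oak: starting material 0.12 M

- [target] at the end for cedar, maple, alder, oak, in this order
- the course of these numbers from the first flask to the last (falls, then rises / rises all the way / falls all the way / rises, then falls / hardly changes)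

- "hardly changes" means that all values lie within two and a half points (for a concentration: within two and a half percent of the largest)
- run time (cedar): 20 min

How long does the enzyme last? The enzyme can use up 0.240 % of the capture agent, so capture is pseudo-first-order, with a constant of 56.0 min⁻¹ acting on complex. In cedar, the lowest charge, I put complex at about 15.0 % of the enzyme still in the round, which gives a trapping half-life near 0.0823 min, far shorter than the 20 min of the run.

How much target does an enzyme release before that? Complex releases target at 5000 min⁻¹ and falls into the trap at 56.0 min⁻¹, while a return to starting material merely gives the enzyme another try. So each enzyme makes on average N = 89.3 turnovers, and the target ceiling C, which is N times the enzyme charge, comes to 2.14 × 10⁻⁴ M. No starting material appears in C.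

Does the way back from target matter? I put C back in. Target and starting material balance at a ratio of 0.248, so in cedar the balance lies near a target level of 0.00743 M. The net release there falls short by the target present as a share of that level, which is 2.88 % at C and on average half of that. Going round once more, I get 2.11 × 10⁻⁴ M for cedar, 2.12 × 10⁻⁴ M for maple, 2.13 × 10⁻⁴ M for alder and 2.14 × 10⁻⁴ M for oak. That is a rise of 1.08 % from cedar to oak, inside the margin of 2.50 %, so the course I commit to is: hardly changes.

The forecast gives 2.110 × 10⁻⁴ M, 2.120 × 10⁻⁴ M, 2.130 × 10⁻⁴ M and 2.130 × 10⁻⁴ M, course hardly changes, with “a slight reverse-reaction correction”.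

The simulation gives 2.11 × 10⁻⁴ M, 2.13 × 10⁻⁴ M, 2.13 × 10⁻⁴ M and 2.14 × 10⁻⁴ M, course hardly changes.

The largest single effect on oak that a simulated run shows is the capture step, the passing of capture agent and complex into trapped intermediate: with that step taken away, oak's target goes from 2.14 × 10⁻⁴ M to 0.0235 M, which is 110 times C. Taken away in cedar, the same step leaves 0.00594 M of target, which is 27.7 times C.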